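How much target stands in each flask at 6.0 h, and is the stop in the earlier runs a balance or an end?

| setting | cedar | elm | alder | oak | red | blue | ochre | green | teal |
|---|---|---|---|---|---|---|---|---|---|
| starting material | 0.10 M | 0.10 M | 0.10 M | 0.16 M | 0.060 M | 0.40 M | 0.060 M | 0.050 M | 0.10 M |
| partner | 0.81 equiv | 1.5 equiv | 2.3 equiv | 0.70 equiv | 2.10 equiv | 1.40 equiv | 1.40 equiv | 2.80 equiv | 0.700 equiv |
| remark | run made earlier | run made earlier | run made earlier | run made earlier |  |  |  |  |  |
| time |  |  |  |  | 6.0 h | 6.0 h | 6.0 h | 6.0 h | 6.0 h |

| cedar: time / h | cedar: target / % | elm: time / h | elm: target / % | alder: time / h | alder: target / % | oak: time / h | oak: target / % |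
|---|---|---|---|---|---|---|---|
| 0.833 | 20.2 | 0.833 | 34.9 | 0.833 | 47.6 | 0.250 | 15.1 |
| 1.50 | 23.6 | 1.50 | 36.5 | 1.50 | 50.5 | 0.500 | 20.2 |
| 2.50 | 24.0 | 2.50 | 37.4 | 2.50 | 50.3 | 1.33 | 27.4 |
| 3.00 | 24.8 | 3.00 | 39.3 | 3.00 | 49.2 | 3.00 | 29.2 |

(each reading ± 1 percentage point)

- the flasks put in order of amount of target, in percent of the starting material charged, best first, at 6.0 h (red / blue / ochre / green / teal)
- the same order at 80 min (red / blue / ochre / green / teal)
- the amount of target, in percent of the starting material charged of the flask you put first, at 6.0 h
- the amount of target, in percent of the starting material charged of the flask you put last, at 6.0 h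

- what was read earlier has a scatter of 1 percentage point, one standard deviation

The runs stop early: cedar reads 23.6% at 1.50 h and 24.8% at 3.00 h, far below its limiting reagent, the partner at 0.81 equiv. I read each plateau in two ways, as thermodynamic and as kinetic control, with y the plateau target as a fraction of the charge (cedar, elm and alder as the mean of the last two readings, oak as its last).

If the stop is a balance, starting material and partner remain beside target:

equilibrium constant = y / [concentration × (1 − y) × (equivalents − y)]

This gives 5.70 M⁻¹, 5.57 M⁻¹ and 5.49 M⁻¹ at 0.10 M, and 6.32 M⁻¹ in oak, which is higher.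

If the stop is an end, starting material is used up, splitting at each moment between partner and a first-order loss. Integrating that split while the partner is consumed gives:

partition concentration = concentration × (1 − y) / ln[equivalents / (equivalents − y)]

The four runs give 0.211 M, 0.209 M, 0.206 M and, for oak, 0.210 M. I carry their mean, 0.209 M, as the partition concentration: the partner concentration at which starting material goes equally to target and to loss. Oak holds this value where the equilibrium constant moves, but one run with a scatter of 1 percentage point makes that a lean and not a proof.

For blue I solve the formula for y, starting from a trial of 66.7%. One pass gives 66.2% and the next 66.5%, so my figure lies between them, at about 66.4%.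

The forecast says blue > green > red > ochre > teal at 6.0 h and blue > green > red > ochre > teal at 80 min, with 63.6% on top and 21.6% last, on the ground that “they look like an equilibrium”. Its blue differs from mine: it implies a partition concentration of 0.240 M.

    intermediate B ⇌ intermediate C (K = 0.320, k = 5.80 × 10⁻⁴ s⁻¹)
    intermediate D ⇌ intermediate B (k = 5.30 × 10⁻⁴ s⁻¹)
    intermediate A → side product (k = 7.40 × 10⁻⁴ s⁻¹)
    starting material ⇌ intermediate A (K = 2.50, k = 5.90 × 10⁻⁴ s⁻¹)
    intermediate B → decomposed reagent (k = 8.60 × 10⁻⁵ s⁻¹)
    intermediate A → intermediate B (k = 8.90 × 10⁻⁵ s⁻¹)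
    starting material + partner → target (k = 0.00220 M⁻¹ s⁻¹)
    intermediate C ⇌ intermediate D (K = 47.0, k = 2.60 × 10⁻⁴ s⁻¹)

The flasks stand as forecast, blue > green > red > ochre > teal at 6.0 h and blue > green > red > ochre > teal at 80 min, with blue at 66.4% and teal at 21.9% at 6.0 h. Blue's 66.4% returns a partition concentration of 0.209 M, and a flask like teal with 2.80 equiv of partner, giving 54.7%, returns 0.209 M. Blue ends with starting material at 0% and side product at 30.0%. As charged, blue's half-life of starting material by the partner step is 0.16 h, shorter than the 0.326 h of its forward turning into intermediate A.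

(The readings are calculated for an exercise, and the scatter is random.)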